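**Retrosynthetic overview**
- Target 22 ← keto nitrile 15: the surviving CH2CN arm is grown into C1'–C4' (DIBAL, Wittig, hydrogenation, 2 MeMgBr), with C4 held as the carbinol, then reoxidized and desilylated.
- 15 ← boronate 13: the C4–C4a bond is formed by adding the aryl boronate to one nitrile; this closes ring B (the pyranone), the only ring made, while ring A (the benzene) is bought.
- Feature used: C2 carries CH3, O1 and two methylene arms, C3 and C1'. With both arms as CH2CN, C2 is prochiral, so closing C4–C4a onto one nitrile creates the C2 stereocentre and the C4 ketone together.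
- 13 ← aryl iodide dinitrile 11 (Miyaura borylation) ← diene 8 (ozonolysis, oximation, dehydration) ← aldehyde 2 + carbinol 3 (fluoride displacement, Dakin oxidation, silylation).

Key step: step 8

Assumption: the sense of induction of the ligand cannot be predicted safely; the enantiomer of t-BuPyOx would be chosen from first runs so that the (R)-ketone is formed.
Remark: the phenol is carried as a triisopropylsilyl ether because an acetal would not be safe in the warm aqueous acid of step 8. The oximes of 10 and the C4 carbinol of 16–20 are isomer mixtures and are left undefined in the SMILES.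

**Step 1**
Reactants: 1 2-bromo-4-fluorobenzaldehyde
Product: 2 2-bromo-4-fluoro-5-iodobenzaldehyde
Conditions: NIS (1.1 equiv), conc. H2SO4, 0 °C to rt
Reagents that add atoms: N-iodosuccinimide, O=C1CCC(=O)N1I
Why: Electrophilic aromatic iodination of a deactivated arene by protonated NIS; C5 is ortho to F, para to Br and meta to CHO and, unlike C3, is not flanked by two halogens, so all three groups direct there.

**Step 2**
Reactants: 2 2-bromo-4-fluoro-5-iodobenzaldehyde; 3 4-methylhepta-1,6-dien-4-ol
Product: 5 2-bromo-5-iodo-4-[(4-methylhepta-1,6-dien-4-yl)oxy]benzaldehyde, via potassium 4-methylhepta-1,6-dien-4-olate 4 (not isolated)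
Conditions: 3 (1.3 equiv), KH (1.25 equiv), THF, 0 °C; then 2, 0 °C to rt
Reagents that add atoms: none
Why: Nucleophilic aromatic substitution through a Meisenheimer adduct: the para-formyl group activates C–F, fluoride is far the best leaving group on the ring, and a tertiary alkoxide without α-hydrogen cannot reduce the aldehyde.

**Step 3**
Reactants: 5 2-bromo-5-iodo-4-[(4-methylhepta-1,6-dien-4-yl)oxy]benzaldehyde
Product: 7 2-bromo-5-iodo-4-[(4-methylhepta-1,6-dien-4-yl)oxy]phenol, via aryl formate 6 (not isolated)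
Conditions: 30% aq. H2O2 (1.5 equiv), H2SO4 (cat.), MeOH, rt
Reagents that add atoms: hydrogen peroxide, OO
Why: Acid-catalysed Dakin oxidation: the hydroperoxy hemiacetal rearranges with migration of the para-alkoxy aryl group to formate 6, which is methanolysed in the same medium, while hydrogen peroxide without a peracid should leave the terminal alkenes and the aryl iodide alone.

**Step 4**
Reactants: 7 2-bromo-5-iodo-4-[(4-methylhepta-1,6-dien-4-yl)oxy]phenol
Product: 8 [2-bromo-5-iodo-4-[(4-methylhepta-1,6-dien-4-yl)oxy]phenoxy]tri(propan-2-yl)silane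
Conditions: i-Pr3SiCl (1.2 equiv), imidazole (2.5 equiv), DMF, rt
Reagents that add atoms: chlorotri(propan-2-yl)silane, CC(C)[Si](Cl)(C(C)C)C(C)C
Why: Imidazole-promoted silylation of the phenol; the aryl triisopropylsilyl ether should withstand ozone, hydride, Grignard reagent and warm aqueous acid and is removed by fluoride at the end.

**Step 5**
Reactants: 8 [2-bromo-5-iodo-4-[(4-methylhepta-1,6-dien-4-yl)oxy]phenoxy]tri(propan-2-yl)silane
Product: 10 3-[5-bromo-2-iodo-4-[tri(propan-2-yl)silyloxy]phenoxy]-3-methylpentanedial dioxime (oxime geometry not defined), via dialdehyde 9 (not isolated)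
Conditions: O3, CH2Cl2, −78 °C (Sudan Red 7B end point); PPh3 (2.2 equiv), −78 to 0 °C; then NH2OH·HCl (6 equiv), NaOAc (6 equiv), EtOH/H2O, 0 °C to rt
Reagents that add atoms: hydroxylamine hydrochloride, Cl.NO
Why: Ozonolysis with reductive work-up cleaves both terminal alkenes, and the β-aryloxy dialdehyde 9 is condensed at once with hydroxylamine in acetate buffer (oxime formation), so it never meets base and should not eliminate the aryloxide.

**Step 6**
Reactants: 10 3-[5-bromo-2-iodo-4-[tri(propan-2-yl)silyloxy]phenoxy]-3-methylpentanedial dioxime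
Product: 11 3-[5-bromo-2-iodo-4-[tri(propan-2-yl)silyloxy]phenoxy]-3-methylpentanedinitrile
Conditions: (CF3CO)2O (2.5 equiv), pyridine (6 equiv), CH2Cl2, 0 °C to rt
Reagents that add atoms: none
Why: Dehydration of the aldoximes through their O-trifluoroacetates (E2 loss of trifluoroacetate) under conditions too weakly basic to deprotonate α to a nitrile.

**Step 7**
Reactants: 11 3-[5-bromo-2-iodo-4-[tri(propan-2-yl)silyloxy]phenoxy]-3-methylpentanedinitrile; 12 bis(pinacolato)diboron
Product: 13 3-[5-bromo-2-(4,4,5,5-tetramethyl-1,3,2-dioxaborolan-2-yl)-4-[tri(propan-2-yl)silyloxy]phenoxy]-3-methylpentanedinitrile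
Conditions: 12 (1.2 equiv), PdCl2(dppf) (3 mol %), KOAc (3 equiv), 1,4-dioxane, 80 °C
Reagents that add atoms: none
Why: Miyaura borylation: oxidative addition of zerovalent palladium is much faster at C–I than at C–Br, and the weak base KOAc allows transmetalation without provoking β-elimination of the aryloxide from the nitriles.

**Step 8**
Reactants: 13 3-[5-bromo-2-(4,4,5,5-tetramethyl-1,3,2-dioxaborolan-2-yl)-4-[tri(propan-2-yl)silyloxy]phenoxy]-3-methylpentanedinitrile
Product: 15 2-[(2R)-7-bromo-2-methyl-4-oxo-6-[tri(propan-2-yl)silyloxy]chroman-2-yl]acetonitrile, via N–H ketimine 14 (not isolated)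
Conditions: Pd(OCOCF3)2 (10 mol %), 4-tert-butyl-2-(pyridin-2-yl)-4,5-dihydrooxazole (12 mol %, the enantiomer found to give 15), CF3CO2H (1.5 equiv), H2O (10 equiv), 2-methyltetrahydrofuran, 60 °C
Reagents that add atoms: water, O
Why: Proposed new method: transmetalation of the boronate to the cationic divalent palladium–pyridine-oxazoline complex gives an arylpalladium species held by O1 and C2 within reach of both cyanomethyl arms; one nitrile coordinates and inserts into the aryl–palladium bond (C4a to the nitrile carbon), CF3CO2H protonates the N-palladated ketimine to release 14 and the catalyst, and water hydrolyses 14 to the C4 ketone. The closest known reaction type is the palladium-catalysed enantioselective desymmetrizing addition of arylboron reagents to prochiral malononitriles; an intramolecular version on an oxygen-tethered 3,3-disubstituted glutaronitrile is not known. Ring B closes in the 6-exo-dig mode, the nitrile nitrogen staying outside the ring. C2 becomes stereogenic only through the choice between its two enantiotopic CH2CN groups, so its configuration is set by the chiral ligand alone, which must place the C2 methyl group and the spectator arm in the less crowded positions of the six-membered insertion transition state. The step needs ring closure to outrun protodeboronation and the C–Br bond to stay intact: the short tether and the geminal disubstitution at C2 favour the intramolecular insertion, the redox-neutral cycle never passes through zerovalent palladium, and the acidic medium keeps the β-aryloxy nitriles from eliminating the aryloxide.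

**Step 9**
Reactants: 15 2-[(2R)-7-bromo-2-methyl-4-oxo-6-[tri(propan-2-yl)silyloxy]chroman-2-yl]acetonitrile
Product: 17 2-[(2S)-7-bromo-4-hydroxy-2-methyl-6-[tri(propan-2-yl)silyloxy]chroman-2-yl]acetaldehyde (both C4 epimers; the descriptor at C2 changes by priority only), via N–H aldimine 16 (not isolated)
Conditions: i-Bu2AlH (3.5 equiv), CH2Cl2, −78 °C; then MeOH, aq. potassium sodium tartrate, rt
Reagents that add atoms: water, O
Why: DIBAL reduction: the ketone gives the benzylic alcohol (C4 epimers are immaterial, since C4 is reoxidized in step 13) and the nitrile stops at the N-aluminated aldimine, which is hydrolysed on work-up to the aldehyde without touching C2.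

**Step 10**
Reactants: 17 2-[(2S)-7-bromo-4-hydroxy-2-methyl-6-[tri(propan-2-yl)silyloxy]chroman-2-yl]acetaldehyde
Product: 18 methyl (E)-4-[(2R)-7-bromo-4-hydroxy-2-methyl-6-[tri(propan-2-yl)silyloxy]chroman-2-yl]but-2-enoate
Conditions: Ph3P=CHCO2Me (1.5 equiv), CH2Cl2, rt (17 used crude)
Reagents that add atoms: methyl (triphenylphosphoranylidene)acetate, COC(=O)C=P(c1ccccc1)(c1ccccc1)c1ccccc1
Why: Wittig olefination with a stabilized ylide, which is (E)-selective and neutral, so no base is present to open the chroman by β-elimination from the aldehyde.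

**Step 11**
Reactants: 18 methyl (E)-4-[(2R)-7-bromo-4-hydroxy-2-methyl-6-[tri(propan-2-yl)silyloxy]chroman-2-yl]but-2-enoate
Product: 19 methyl 4-[(2R)-7-bromo-4-hydroxy-2-methyl-6-[tri(propan-2-yl)silyloxy]chroman-2-yl]butanoate
Conditions: H2 (3 atm), RhCl(PPh3)3 (5 mol %), toluene/EtOH, 40 °C
Reagents that add atoms: none
Why: Homogeneous hydrogenation with Wilkinson's catalyst saturates the disubstituted enoate C=C bond and, unlike palladium on carbon, should not cleave the aryl C–Br or the benzylic C–O bond.

**Step 12**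
Reactants: 19 methyl 4-[(2R)-7-bromo-4-hydroxy-2-methyl-6-[tri(propan-2-yl)silyloxy]chroman-2-yl]butanoate
Product: 20 (2R)-7-bromo-2-(4-hydroxy-4-methylpentyl)-2-methyl-6-[tri(propan-2-yl)silyloxy]chroman-4-ol (both C4 epimers)
Conditions: MeMgBr (5 equiv), THF, 0 °C to rt; then pH 7 phosphate buffer
Reagents that add atoms: methylmagnesium bromide, C[Mg]Br
Why: Double Grignard addition to the ester (through the methyl ketone) builds the tertiary carbinol, the C4 alkoxide formed first keeps that position masked, and the aryl bromide does not exchange with MeMgBr.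

**Step 13**
Reactants: 20 (2R)-7-bromo-2-(4-hydroxy-4-methylpentyl)-2-methyl-6-[tri(propan-2-yl)silyloxy]chroman-4-ol
Product: 21 (2R)-7-bromo-2-(4-hydroxy-4-methylpentyl)-2-methyl-6-[tri(propan-2-yl)silyloxy]chroman-4-one
Conditions: MnO2 (activated, 15 equiv), CH2Cl2, rt
Reagents that add atoms: none
Why: Manganese dioxide oxidation of the benzylic secondary alcohol only; the tertiary alcohol cannot be oxidized and the neutral heterogeneous conditions leave C2 intact.

**Step 14**
Reactants: 21 (2R)-7-bromo-2-(4-hydroxy-4-methylpentyl)-2-methyl-6-[tri(propan-2-yl)silyloxy]chroman-4-one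
Product: 22 (2R)-7-bromo-6-hydroxy-2-(4-hydroxy-4-methylpentyl)-2-methylchroman-4-one
Conditions: Bu4NF (1.1 equiv), AcOH (1.1 equiv), THF, 0 °C
Reagents that add atoms: none
Why: Fluoride-induced desilylation of the aryl silyl ether; acetic acid buffers the phenoxide so that the chromanone is not exposed to base, which could open and reclose ring B (retro-oxa-Michael) and erode C2.

**Compound list**
1 | 2-bromo-4-fluorobenzaldehyde | O=Cc1ccc(F)cc1Br | starting material
2 | 2-bromo-4-fluoro-5-iodobenzaldehyde | O=Cc1cc(I)c(F)cc1Br | intermediate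
3 | 4-methylhepta-1,6-dien-4-ol | C=CCC(C)(O)CC=C | starting material
4 | potassium 4-methylhepta-1,6-dien-4-olate (not isolated) | C=CCC(C)([O-])CC=C.[K+] | intermediate
5 | 2-bromo-5-iodo-4-[(4-methylhepta-1,6-dien-4-yl)oxy]benzaldehyde | O=Cc1cc(I)c(OC(C)(CC=C)CC=C)cc1Br | intermediate
6 | 2-bromo-5-iodo-4-[(4-methylhepta-1,6-dien-4-yl)oxy]phenyl formate (not isolated) | O=COc1cc(I)c(OC(C)(CC=C)CC=C)cc1Br | intermediate
7 | 2-bromo-5-iodo-4-[(4-methylhepta-1,6-dien-4-yl)oxy]phenol | Oc1cc(I)c(OC(C)(CC=C)CC=C)cc1Br | intermediate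
8 | [2-bromo-5-iodo-4-[(4-methylhepta-1,6-dien-4-yl)oxy]phenoxy]tri(propan-2-yl)silane | CC(C)[Si](Oc1cc(I)c(OC(C)(CC=C)CC=C)cc1Br)(C(C)C)C(C)C | intermediate
9 | 3-[5-bromo-2-iodo-4-[tri(propan-2-yl)silyloxy]phenoxy]-3-methylpentanedial (not isolated) | CC(C)[Si](Oc1cc(I)c(OC(C)(CC=O)CC=O)cc1Br)(C(C)C)C(C)C | intermediate
10 | 3-[5-bromo-2-iodo-4-[tri(propan-2-yl)silyloxy]phenoxy]-3-methylpentanedial dioxime (oxime geometry not defined) | CC(C)[Si](Oc1cc(I)c(OC(C)(CC=NO)CC=NO)cc1Br)(C(C)C)C(C)C | intermediate
11 | 3-[5-bromo-2-iodo-4-[tri(propan-2-yl)silyloxy]phenoxy]-3-methylpentanedinitrile | CC(C)[Si](Oc1cc(I)c(OC(C)(CC#N)CC#N)cc1Br)(C(C)C)C(C)C | intermediate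
12 | bis(pinacolato)diboron | CC1(C)OB(OC1(C)C)B1OC(C)(C)C(C)(C)O1 | starting material
13 | 3-[5-bromo-2-(4,4,5,5-tetramethyl-1,3,2-dioxaborolan-2-yl)-4-[tri(propan-2-yl)silyloxy]phenoxy]-3-methylpentanedinitrile | CC(C)[Si](Oc1cc(B2OC(C)(C)C(C)(C)O2)c(OC(C)(CC#N)CC#N)cc1Br)(C(C)C)C(C)C | intermediate
14 | 2-[(2S)-7-bromo-4-imino-2-methyl-6-[tri(propan-2-yl)silyloxy]chroman-2-yl]acetonitrile (not isolated; same spatial arrangement as 15, descriptor changed by priority) | N#CC[C@]1(C)CC(=N)c2cc(O[Si](C(C)C)(C(C)C)C(C)C)c(Br)cc2O1 | intermediate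
15 | 2-[(2R)-7-bromo-2-methyl-4-oxo-6-[tri(propan-2-yl)silyloxy]chroman-2-yl]acetonitrile | N#CC[C@]1(C)CC(=O)c2cc(O[Si](C(C)C)(C(C)C)C(C)C)c(Br)cc2O1 | intermediate
16 | (2R)-7-bromo-2-(2-iminoethyl)-2-methyl-6-[tri(propan-2-yl)silyloxy]chroman-4-ol (not isolated; C4 epimers) | N=CC[C@]1(C)CC(O)c2cc(O[Si](C(C)C)(C(C)C)C(C)C)c(Br)cc2O1 | intermediate
17 | 2-[(2S)-7-bromo-4-hydroxy-2-methyl-6-[tri(propan-2-yl)silyloxy]chroman-2-yl]acetaldehyde (C4 epimers) | O=CC[C@]1(C)CC(O)c2cc(O[Si](C(C)C)(C(C)C)C(C)C)c(Br)cc2O1 | intermediate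
18 | methyl (E)-4-[(2R)-7-bromo-4-hydroxy-2-methyl-6-[tri(propan-2-yl)silyloxy]chroman-2-yl]but-2-enoate (C4 epimers) | COC(=O)/C=C/C[C@]1(C)CC(O)c2cc(O[Si](C(C)C)(C(C)C)C(C)C)c(Br)cc2O1 | intermediate
19 | methyl 4-[(2R)-7-bromo-4-hydroxy-2-methyl-6-[tri(propan-2-yl)silyloxy]chroman-2-yl]butanoate (C4 epimers) | COC(=O)CCC[C@]1(C)CC(O)c2cc(O[Si](C(C)C)(C(C)C)C(C)C)c(Br)cc2O1 | intermediate
20 | (2R)-7-bromo-2-(4-hydroxy-4-methylpentyl)-2-methyl-6-[tri(propan-2-yl)silyloxy]chroman-4-ol (C4 epimers) | CC(C)(O)CCC[C@]1(C)CC(O)c2cc(O[Si](C(C)C)(C(C)C)C(C)C)c(Br)cc2O1 | intermediate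
21 | (2R)-7-bromo-2-(4-hydroxy-4-methylpentyl)-2-methyl-6-[tri(propan-2-yl)silyloxy]chroman-4-one | CC(C)(O)CCC[C@]1(C)CC(=O)c2cc(O[Si](C(C)C)(C(C)C)C(C)C)c(Br)cc2O1 | intermediate
22 | (2R)-7-bromo-6-hydroxy-2-(4-hydroxy-4-methylpentyl)-2-methylchroman-4-one | CC(C)(O)CCC[C@]1(C)CC(=O)c2cc(O)c(Br)cc2O1 | target

**Step count**
Total: 14 steps. Longest linear sequence: 14 steps (1 to 22).

**Steps most likely to fail**

1. Step 8. Insertion into the nitrile may be slower than protodeboronation of the electron-rich ortho-alkoxy aryl boronate, or the catalyst may discriminate poorly between the two enantiotopic nitriles. The fallback gives up catalyst control for resolution. It sets out from 13: [Rh(OH)(cod)]2 (3 mol %) in dioxane/H2O at 80 °C would bring about the known monovalent-rhodium addition of an aryl boronate to a nitrile, which needs no acid and has fast transmetalation. This should give the racemic ketimine F1 and, after hydrolysis in the wet medium, the racemic keto nitrile F2. Preparative supercritical-fluid chromatography on an amylose tris(3,5-dimethylphenylcarbamate) phase would separate the enantiomers; the (S)-keto nitrile F3 is set aside and the (R)-enantiomer is 15, where the route is rejoined.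

2. Step 5. The aryloxide may be lost by β-elimination from the dialdehyde, or the 1,5-dialdehyde may cyclocondense with hydroxylamine to a pyridine with expulsion of the phenol. The fallback reaches the nitriles through the acid oxidation level and sets out from 8. Ozonolysis (Me2S work-up) followed in the same flask by Pinnick oxidation (NaClO2, NaH2PO4, 2-methylbut-2-ene, t-BuOH/H2O) would oxidize 9 as it forms, in a weakly acidic medium free of nitrogen nucleophiles, to the diacid F4, a β-aryloxy acid that does not eliminate readily. Amide coupling (EDC·HCl, ammonium 1-hydroxybenzotriazolate, DMF) would give the diamide F5, and dehydration with (CF3CO)2O/pyridine would return the route to 11.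

3. Step 2. The hindered alkoxide may attack the formyl group (hemiacetal alkoxide, then hydride transfer between aldehyde molecules) faster than it displaces fluoride next to the iodine. The fallback changes the activating group to a nitrile, which does not take up alkoxide irreversibly, and sets out from 2. NH2OH·HCl and HCO2Na in refluxing HCO2H would convert 2 through the aldoxime F6 into 2-bromo-4-fluoro-5-iodobenzonitrile F7. Displacement of fluoride by alkoxide 4 (KH, THF, 0 °C to rt) would give the ether nitrile F8. i-Bu2AlH (1.2 equiv, toluene, −78 °C) followed by aqueous tartaric acid would give the aldimine F9 and, on its hydrolysis, aldehyde 5, where the route is rejoined.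

**Further compounds**
F1 | step 8 | rac-2-[7-bromo-4-imino-2-methyl-6-[tri(propan-2-yl)silyloxy]chroman-2-yl]acetonitrile | N#CCC1(C)CC(=N)c2cc(O[Si](C(C)C)(C(C)C)C(C)C)c(Br)cc2O1
F2 | step 8 | rac-2-[7-bromo-2-methyl-4-oxo-6-[tri(propan-2-yl)silyloxy]chroman-2-yl]acetonitrile | N#CCC1(C)CC(=O)c2cc(O[Si](C(C)C)(C(C)C)C(C)C)c(Br)cc2O1
F3 | step 8 | 2-[(2S)-7-bromo-2-methyl-4-oxo-6-[tri(propan-2-yl)silyloxy]chroman-2-yl]acetonitrile | N#CC[C@@]1(C)CC(=O)c2cc(O[Si](C(C)C)(C(C)C)C(C)C)c(Br)cc2O1
F4 | step 5 | 3-[5-bromo-2-iodo-4-[tri(propan-2-yl)silyloxy]phenoxy]-3-methylpentanedioic acid | CC(C)[Si](Oc1cc(I)c(OC(C)(CC(=O)O)CC(=O)O)cc1Br)(C(C)C)C(C)C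
F5 | step 5 | 3-[5-bromo-2-iodo-4-[tri(propan-2-yl)silyloxy]phenoxy]-3-methylpentanediamide | CC(C)[Si](Oc1cc(I)c(OC(C)(CC(N)=O)CC(N)=O)cc1Br)(C(C)C)C(C)C
F6 | step 2 | 2-bromo-4-fluoro-5-iodobenzaldehyde oxime | ON=Cc1cc(I)c(F)cc1Br
F7 | step 2 | 2-bromo-4-fluoro-5-iodobenzonitrile | N#Cc1cc(I)c(F)cc1Br
F8 | step 2 | 2-bromo-5-iodo-4-[(4-methylhepta-1,6-dien-4-yl)oxy]benzonitrile | N#Cc1cc(I)c(OC(C)(CC=C)CC=C)cc1Br
F9 | step 2 | 1-[2-bromo-5-iodo-4-[(4-methylhepta-1,6-dien-4-yl)oxy]phenyl]methanimine | N=Cc1cc(I)c(OC(C)(CC=C)CC=C)cc1Br
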